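**The task.** 3 questions are put to two flasks that differ in time.

common to all: left-handed substrate 0.050 M; right-handed substrate 0.050 M

| run | partner | precatalyst | remark | time |
|---|---|---|---|---|
| ochre | 1.5 equiv | 1.4 mol% | run made earlier |  |
| teal | 1.5 equiv | 2.2 mol% | run made earlier |  |
| theta | 1.50 equiv | 1 mol% |  | 10 h |
| beta | 1.50 equiv | 1 mol% |  | 20 h |

- ochre (time / h: right-handed substrate / %, left-handed substrate / %, left-handed product / %): 2.00: 46.5, 44.2, 6.0; 4.00: 40.2, 37.3, 16.6; 6.00: 35.3, 31.7, 24.5; 8.00: 30.1, 27.5, 32.2
- teal (time / h: right-handed substrate / %, left-handed substrate / %, left-handed product / %): 0.667: 49.1, 49.0, 1.7; 1.33: 47.1, 44.6, 5.0; 3.00: 41.3, 36.6, 16.2; 8.00: 24.8, 21.4, 41.2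

(readings scatter by 0.3 percentage points)

* the flask that ends with the higher excess of right-handed substrate over left-handed substrate among what is left of the two, or "neither" when 2 percentage points or less lies between them (theta / beta / neither)
* excess of right-handed substrate over left-handed substrate among what is left of the two at the end, theta
* excess of right-handed substrate over left-handed substrate among what is left of the two at the end, beta

- free catalyst is single-handed; left-handed substrate and right-handed substrate are mirror images of each other, charged as a racemate, each of them at the stated concentration
- an excess is the difference of the two amounts in percent of their sum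
- an excess is below zero if the other one leads

**First extreme.** If the substrates never crossed, left-handed product could come from left-handed substrate and nothing else. But the ochre run at 8.00 h has lost 22 percentage points of left-handed substrate and holds 32.2 % of left-handed product, which is more than that loss. With the same total left, that version would show an excess of 38.2 %, while the ochre run reads 4.51 %.

**Second extreme.** Instant crossing (racemisation, as in a dynamic kinetic resolution) would hold the excess at zero.

**Between them.** The catalyst's preference pushes the excess up in step with the loading, while crossing pulls it back in step with the excess, so a balance should stand in proportion to the loading. The teal run reads 7.36 % at 8.00 h, and the ratio of 1.63 to the ochre reading lies near the loading ratio of 1.57. Carried to 1 mol%, the teal reading gives 3.35 % and the ochre reading 3.22 %. This scaled excess, a run's late excess times the new loading over its own, is the reckoning here for both flasks, so it expects neither to lead.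

**The forecast.** The forecast says 3.4 % for theta, 3.4 % for beta and neither, slightly above the reckoning here: “At 1 mol%, I expect about 3.4% at both 10 and 20 h, hence neither.”

**The result.**

    free catalyst + left-handed substrate ⇌ catalyst intermediate A (K = 180 M⁻¹, k = 48.0 M⁻¹ min⁻¹)
    free catalyst + right-handed substrate ⇌ catalyst intermediate B (K = 76.0 M⁻¹, k = 150 M⁻¹ min⁻¹)
    partner + catalyst intermediate A → free catalyst + left-handed product (k = 4.80 M⁻¹ min⁻¹)
    partner + catalyst intermediate B → free catalyst + right-handed product (k = 1.70 M⁻¹ min⁻¹)
    left-handed substrate ⇌ right-handed substrate (k = 0.00760 min⁻¹)
    partner + precatalyst → free catalyst + spent reagent (k = 0.180 M⁻¹ min⁻¹)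

Theta ends at 3.62 % and beta at 2.64 %, so neither leads, the gap of 0.98 points being less than 2 points. The scaled excess of 3.35 % lies between them, and close to the 3.42 % of beta stopped at 5.0 h. A difference between the substrates, left to crossing, halves in 0.760 h, shorter than theta's 10 h. Meanwhile [partner] stands at 46 % of its charge at the end of theta and 19 % at the end of beta. With the partner raised, beta's answer has moved 5 points at 2.21 equiv.

All runs are calculated for substances that don't exist.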